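**Retrosynthetic overview**

- The strategy rests on the pyrrole ring N1–C2(CO2Me)–C3(indole A)–C4(indole B)–C5(H). C4–C5–N1 is a three-atom unit carrying one indole and one hydrogen, and C2–C3 is a two-atom unit carrying the ester and the other indole.
- Key disconnection: bonds C3–C4 and N1–C2, by a rhodium-catalysed denitrogenative [3+2] of a 4-(indol-3-yl)-1-tosyl-1,2,3-triazole with the methyl enol ether of the indolepyruvate, followed by loss of methanol across C2/C3.
- Both partners come from one N-tosylated 5-bromoindole-3-carbaldehyde. One-carbon homologation to the 3-ethynylindole and cycloaddition with tosyl azide give the triazole; Horner–Wadsworth–Emmons olefination gives the enol ether.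
- Ring order: the two indoles are bought intact, the triazole is built and then spent, and the pyrrole is the only ring formed in the product. The three tosyl groups are removed in the last step.

Key step: step 5

Remark: the olefination of step 4 is assumed to give mainly the Z enol ether. The E isomer would serve equally, since the alkene geometry is lost in step 5.

**Route**

Step 1
Reactants: 1 5-bromo-1H-indole-3-carbaldehyde; 2 p-toluenesulfonyl chloride
Product: 3 5-bromo-1-tosyl-1H-indole-3-carbaldehyde
Conditions: TsCl, Et3N, DMAP (cat.), CH2Cl2, 0 °C → rt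
Reagents that add atoms: p-toluenesulfonyl chloride, Cc1ccc(cc1)S(=O)(=O)Cl
Why: N-sulfonylation of the acidic N–H of the vinylogous formamide under DMAP catalysis; the tosyl group makes the aldehyde a normal electrophile and deactivates the indole C2=C3 bond for the later carbene step.

Step 2
Reactants: 3 5-bromo-1-tosyl-1H-indole-3-carbaldehyde; 4 (trimethylsilyl)diazomethane
Product: 6 5-bromo-3-ethynyl-1-tosyl-1H-indole, via diazoalkene 5 (not isolated)
Conditions: Me3SiCHN2, LiN(i-Pr)2, THF, −78 °C; then 3, −78 °C → rt; aq. NH4Cl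
Reagents that add atoms: (trimethylsilyl)diazomethane, C[Si](C)(C)C=[N+]=[N-]
Why: Colvin rearrangement, in which the lithiated silyldiazomethane adds to the aldehyde, Peterson-type loss of lithium trimethylsilanolate gives diazoalkene 5, and loss of N2 with a 1,2-shift in the alkylidene carbene gives the terminal alkyne; the methanol-free medium at low temperature should spare the N-tosyl group, which methoxide would attack on a 3-formylindole, and the aryl bromide.

Step 3
Reactants: 6 5-bromo-3-ethynyl-1-tosyl-1H-indole; 7 tosyl azide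
Product: 8 5-bromo-1-tosyl-3-(1-tosyl-1H-1,2,3-triazol-4-yl)-1H-indole
Conditions: TsN3 (1.0 equiv), Cu(O2CC4H3S) (copper thiophene-2-carboxylate, monovalent copper, 10 mol %), PhMe, 0 °C → rt
Reagents that add atoms: tosyl azide, Cc1ccc(cc1)S(=O)(=O)N=[N+]=[N-]
Why: copper-catalysed azide–alkyne cycloaddition of a sulfonyl azide, which gives the 1-sulfonyl-4-aryl triazole regiospecifically through the copper acetylide; the carboxylate catalyst in a non-basic apolar medium should keep the cuprated triazole from opening to a ketenimine.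

Step 4
Reactants: 3 5-bromo-1-tosyl-1H-indole-3-carbaldehyde; 9 methyl 2-(dimethoxyphosphoryl)-2-methoxyacetate
Product: 10 methyl (2Z)-3-(5-bromo-1-tosyl-1H-indol-3-yl)-2-methoxyprop-2-enoate
Conditions: 9, LiN(SiMe3)2, THF, −78 °C; then 3, −78 °C → rt
Reagents that add atoms: methyl 2-(dimethoxyphosphoryl)-2-methoxyacetate, COC(C(=O)OC)P(=O)(OC)OC
Why: Horner–Wadsworth–Emmons olefination of an aromatic aldehyde with the lithium salt of an α-methoxy phosphonoacetate, expected to favour the Z enol ether (ester trans to the indole); the amide base is not nucleophilic, so the N-tosyl group should survive.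

Step 5
Reactants: 8 5-bromo-1-tosyl-3-(1-tosyl-1H-1,2,3-triazol-4-yl)-1H-indole; 10 methyl (2Z)-3-(5-bromo-1-tosyl-1H-indol-3-yl)-2-methoxyprop-2-enoate
Product: 13 methyl 3,4-bis(5-bromo-1-tosyl-1H-indol-3-yl)-1-tosyl-1H-pyrrole-2-carboxylate, via diazo imine 11 (not isolated), via methoxy dihydropyrrole 12 (not isolated)
Conditions: Rh2(O2CC7H15)4 (2 mol %), 10 (1.5 equiv), slow addition of 8, dry ClCH2CH2Cl, 80 °C; then CF3SO3H (20 mol %), 60 °C
Reagents that add atoms: none
Why: Proposed new method: Triazole 8 opens reversibly to diazo imine 11, which Rh2(O2CC7H15)4 (divalent rhodium) decomposes with loss of N2 to an electrophilic α-imino carbene at the carbon that bears indole B; the enol ether of 10 attacks it through the oxygen-remote carbon that bears indole A (bond C3–C4), the sulfonamide nitrogen of the resulting zwitterion adds to the oxocarbenium carbon (bond N1–C2) to give 12, and triflic acid then ionises the C2 methoxy group so that loss of the C3 proton leaves the aromatic N-tosyl pyrrole 13. The closest known reaction is the dirhodium-catalysed transannulation of 1-sulfonyl-1,2,3-triazoles with alkyl vinyl ethers and acid-induced loss of the alcohol; new here is the trisubstituted, captodative α-methoxy acrylate as the two-carbon partner, whose ester lowers the nucleophilicity of the alkene and destabilises the N-sulfonyl iminium ion of the elimination, which is why a strong acid is used. The pyrrole ring closes by attack of nitrogen on the C=O+ bond of the oxocarbenium ion, a 5-exo-trig closure, or equivalently by cyclopropanation and ring expansion of the donor-acceptor cyclopropyl imine to the same 12. No stereocentre survives: C2 and C3 of 12 form without control and both are erased, like the alkene geometry of 10, on aromatisation. The step needs regioselectivity (ester next to nitrogen, the indoles on C3 and C4) and chemoselectivity for the enol ether over the indole double bonds; the first is secured by the polarity of the partners (carbene carbon to the β-carbon, nitrogen to the acetal carbon), the second by the tosyl groups on both indoles and by keeping 10 in excess while 8 is added slowly, and since one partner acts only as electrophile and the other only as nucleophile, neither can couple with itself to a pyrrole.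

Step 6
Reactants: 13 methyl 3,4-bis(5-bromo-1-tosyl-1H-indol-3-yl)-1-tosyl-1H-pyrrole-2-carboxylate
Product: 14 methyl 3,4-bis(5-bromo-1H-indol-3-yl)-1H-pyrrole-2-carboxylate
Conditions: Cs2CO3 (6 equiv), dry MeOH/THF, rt → 50 °C
Reagents that add atoms: none
Why: nucleophilic cleavage of the three N–S bonds by methoxide formed in situ (attack at sulfur, with pyrrolide and indolide as leaving groups), the pyrrole sulfonamide next to the ester going first; in methanol the methyl ester can only exchange with itself and the aryl bromides are inert.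

**Compound list**

1 | 5-bromo-1H-indole-3-carbaldehyde | O=Cc1c[nH]c2ccc(Br)cc12 | starting material
2 | p-toluenesulfonyl chloride | Cc1ccc(cc1)S(=O)(=O)Cl | starting material
3 | 5-bromo-1-tosyl-1H-indole-3-carbaldehyde | O=Cc1cn(S(=O)(=O)c2ccc(C)cc2)c2ccc(Br)cc12 | intermediate
4 | (trimethylsilyl)diazomethane | C[Si](C)(C)C=[N+]=[N-] | starting material
5 | 5-bromo-3-(2-diazoethenyl)-1-tosyl-1H-indole (diazoalkene) | [N-]=[N+]=C=Cc1cn(S(=O)(=O)c2ccc(C)cc2)c2ccc(Br)cc12 | intermediate
6 | 5-bromo-3-ethynyl-1-tosyl-1H-indole | C#Cc1cn(S(=O)(=O)c2ccc(C)cc2)c2ccc(Br)cc12 | intermediate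
7 | tosyl azide | Cc1ccc(cc1)S(=O)(=O)N=[N+]=[N-] | starting material
8 | 5-bromo-1-tosyl-3-(1-tosyl-1H-1,2,3-triazol-4-yl)-1H-indole | Cc1ccc(cc1)S(=O)(=O)n1cc(nn1)-c1cn(S(=O)(=O)c2ccc(C)cc2)c2ccc(Br)cc12 | intermediate
9 | methyl 2-(dimethoxyphosphoryl)-2-methoxyacetate | COC(C(=O)OC)P(=O)(OC)OC | starting material
10 | methyl (2Z)-3-(5-bromo-1-tosyl-1H-indol-3-yl)-2-methoxyprop-2-enoate | COC(=O)/C(OC)=C/c1cn(S(=O)(=O)c2ccc(C)cc2)c2ccc(Br)cc12 | intermediate
11 | N-[(1E)-2-(5-bromo-1-tosyl-1H-indol-3-yl)-2-diazoethylidene]-4-methylbenzenesulfonamide (diazo imine) | Cc1ccc(cc1)S(=O)(=O)/N=C/C(=[N+]=[N-])c1cn(S(=O)(=O)c2ccc(C)cc2)c2ccc(Br)cc12 | intermediate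
12 | methyl 3,4-bis(5-bromo-1-tosyl-1H-indol-3-yl)-2-methoxy-1-tosyl-2,3-dihydro-1H-pyrrole-2-carboxylate (mixture of diastereomers, C2 and C3 undefined) | COC(=O)C1(OC)N(S(=O)(=O)c2ccc(C)cc2)C=C(c2cn(S(=O)(=O)c3ccc(C)cc3)c3ccc(Br)cc23)C1c1cn(S(=O)(=O)c2ccc(C)cc2)c2ccc(Br)cc12 | intermediate
13 | methyl 3,4-bis(5-bromo-1-tosyl-1H-indol-3-yl)-1-tosyl-1H-pyrrole-2-carboxylate | COC(=O)c1n(S(=O)(=O)c2ccc(C)cc2)cc(-c2cn(S(=O)(=O)c3ccc(C)cc3)c3ccc(Br)cc23)c1-c1cn(S(=O)(=O)c2ccc(C)cc2)c2ccc(Br)cc12 | intermediate
14 | methyl 3,4-bis(5-bromo-1H-indol-3-yl)-1H-pyrrole-2-carboxylate | COC(=O)c1[nH]cc(-c2c[nH]c3ccc(Br)cc23)c1-c1c[nH]c2ccc(Br)cc12 | target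

**Step count**

Total steps: 6. Longest linear sequence: 5 (steps 1, 2, 3, 5, 6).

**Steps most likely to fail**

Step 5. The captodative, hindered enol ether may be too poor a nucleophile to intercept the carbene. The carbene would then be diverted to attack by the ester carbonyl oxygen, to dimerisation or to reaction with adventitious water. The acid-induced loss of methanol may also stall at the ester-destabilised iminium stage. The fallback takes the ester out of the cycloaddition and sets out from 3 and 8.
- Wittig reaction of 3 with the ylide from (methoxymethyl)triphenylphosphonium chloride and KOtBu in THF should give 5-bromo-3-(2-methoxyethenyl)-1-tosyl-1H-indole F1, an ordinary 1,2-disubstituted alkyl enol ether of the known partner class.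
- Transannulation of F1 with 8 under Rh2(O2CC7H15)4 should give 3,4-bis(5-bromo-1-tosyl-1H-indol-3-yl)-2-methoxy-1-tosyl-2,3-dihydro-1H-pyrrole F2, which is not isolated. Acid should convert it into 3,4-bis(5-bromo-1-tosyl-1H-indol-3-yl)-1-tosyl-1H-pyrrole F3.
- KOH in aqueous dioxane at 90 °C should remove the three tosyl groups to give 3,4-bis(5-bromo-1H-indol-3-yl)-1H-pyrrole F4, which is handled under argon.
- Cl3CCOCl in Et2O should acylate one of the two equivalent free pyrrole α-positions to give 1-[3,4-bis(5-bromo-1H-indol-3-yl)-1H-pyrrol-2-yl]-2,2,2-trichloroethan-1-one F5.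
- NaOMe in MeOH should cleave F5 in haloform fashion to the methyl ester, so the fallback comes back to the route at 14.

Step 6. Cleavage at the two indole nitrogens may be incomplete, and the pyrrole or indole anions may be N-methylated by the methyl tosylate that the cleavage releases. The fallback sets out from 13. KOH in aqueous dioxane at 80 °C should remove all three tosyl groups as the sulfonate salt, which is not an alkylating agent, and saponify the ester. Careful acidification at 0 °C should then give 3,4-bis(5-bromo-1H-indol-3-yl)-1H-pyrrole-2-carboxylic acid F6. Selective O-methylation of the acid with Me3SiCHN2 (compound 4) in MeOH/PhMe at 0 °C should leave the three N–H groups untouched, and the fallback comes back to the route at 14.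

Step 2. The lithiated diazomethane or the lithium silanolate may attack the sulfonyl group, indole C2 may be deprotonated, or the alkylidene carbene may be diverted before the 1,2-shift. The fallback avoids diazo and carbene chemistry and sets out from 3. Wittig bromomethylenation with the ylide from (bromomethyl)triphenylphosphonium bromide and KOtBu in THF at −78 °C should give 5-bromo-3-[(Z)-2-bromoethenyl]-1-tosyl-1H-indole F7. Anti elimination of HBr with a further portion of KOtBu (THF, −78 °C → rt) should give the alkyne, and the fallback comes back to the route at 6.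

**Further compounds**

F1 | step 5 | 5-bromo-3-[(E)-2-methoxyethenyl]-1-tosyl-1H-indole (E/Z mixture; E drawn) | CO/C=C/c1cn(S(=O)(=O)c2ccc(C)cc2)c2ccc(Br)cc12
F2 | step 5 | 3,4-bis(5-bromo-1-tosyl-1H-indol-3-yl)-2-methoxy-1-tosyl-2,3-dihydro-1H-pyrrole (not isolated; C2 and C3 undefined) | COC1N(S(=O)(=O)c2ccc(C)cc2)C=C(c2cn(S(=O)(=O)c3ccc(C)cc3)c3ccc(Br)cc23)C1c1cn(S(=O)(=O)c2ccc(C)cc2)c2ccc(Br)cc12
F3 | step 5 | 3,4-bis(5-bromo-1-tosyl-1H-indol-3-yl)-1-tosyl-1H-pyrrole | c1n(S(=O)(=O)c2ccc(C)cc2)cc(-c2cn(S(=O)(=O)c3ccc(C)cc3)c3ccc(Br)cc23)c1-c1cn(S(=O)(=O)c2ccc(C)cc2)c2ccc(Br)cc12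
F4 | step 5 | 3,4-bis(5-bromo-1H-indol-3-yl)-1H-pyrrole | c1[nH]cc(-c2c[nH]c3ccc(Br)cc23)c1-c1c[nH]c2ccc(Br)cc12
F5 | step 5 | 1-[3,4-bis(5-bromo-1H-indol-3-yl)-1H-pyrrol-2-yl]-2,2,2-trichloroethan-1-one | O=C(c1[nH]cc(-c2c[nH]c3ccc(Br)cc23)c1-c1c[nH]c2ccc(Br)cc12)C(Cl)(Cl)Cl
F6 | step 6 | 3,4-bis(5-bromo-1H-indol-3-yl)-1H-pyrrole-2-carboxylic acid | OC(=O)c1[nH]cc(-c2c[nH]c3ccc(Br)cc23)c1-c1c[nH]c2ccc(Br)cc12
F7 | step 2 | 5-bromo-3-[(Z)-2-bromoethenyl]-1-tosyl-1H-indole | Br/C=C\c1cn(S(=O)(=O)c2ccc(C)cc2)c2ccc(Br)cc12
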